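The C3–C3' bond is cut last, giving two (4R)-4-arylchroman-2-ones. The unprimed one rests on the C4–C4a disconnection: its 4-hydroxyphenyl ring, C4, C3 and C2 are the carbon chain of L-tyrosine. C4 lies para to the phenolic oxygen, so oxidation turns it into the exocyclic carbon of a para-quinone methide. C4a of the phloroglucinol ring, ortho and para to two ether oxygens, then adds to it. This single operation forms C4–C4a, closes the lactone ring and passes the tyrosine stereocentre, kept at C3 as an azide, on to C4. Its precursor is the 3,5-bis(benzyloxy)phenyl ester of (S)-2-azido-3-(4-hydroxyphenyl)propanoic acid with the phenol free.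

Key step: step 5

Remark on stereochemistry: the SMILES reads as (3S,4R,3'S,4'R). In both lactone rings the C4 aryl group and the C3–C3' bond are cis, so the hydrogens at C3 and C3' must arrive last, anti to the aryl groups.

Remark on the primed ring: it carries five oxygens. 2,3,4-Trihydroxybenzaldehyde brings three, and two formyl-to-hydroxyl exchanges add the others. Its crowded benzyloxy groups make this arene a weaker π-nucleophile and easier for DDQ to oxidise than the phloroglucinol ring. The primed lactone is therefore made by established catalysis, and the untested reaction is used once.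

Assumption: 3,5-bis(benzyloxy)phenol, the stabilised ylide, 4-(benzyloxy)phenylboronic acid, the anomeric amide reagent and (R)-SEGPHOS are taken as commercial.

Step 1
Reactants: 1 L-tyrosine
Product: 2 (S)-2-azido-3-(4-hydroxyphenyl)propanoic acid
Conditions: imidazole-1-sulfonyl azide hydrogen sulfate, K2CO3, CuSO4·5H2O (cat.), MeOH/H2O, rt; acidic work-up
Reagents that add atoms: imidazole-1-sulfonyl azide hydrogen sulfate, [N-]=[N+]=NS(=O)(=O)n1ccnc1.OS(=O)(=O)O
Why: Copper-catalysed diazo transfer turns NH2 into N3 by adding two nitrogens to the amine nitrogen, so the C–N bond and the (S) centre (future C3) are untouched.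

Step 2
Reactants: 2 (S)-2-azido-3-(4-hydroxyphenyl)propanoic acid
Product: 4 (S)-2-azido-3-[4-(tert-butyldimethylsilyloxy)phenyl]propanoic acid, via bis-silyl derivative 3 (not isolated)
Conditions: TBSCl (2.5 equiv), imidazole, DMF, rt; then THF/H2O/AcOH, rt
Reagents that add atoms: tert-butyldimethylsilyl chloride, CC(C)(C)[Si](C)(C)Cl
Why: Silylation of both acidic OH groups followed by selective solvolysis of the far more labile silyl ester leaves the aryl silyl ether, which keeps the tyrosine phenol from competing as a nucleophile in step 3.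

Step 3
Reactants: 4 (S)-2-azido-3-[4-(tert-butyldimethylsilyloxy)phenyl]propanoic acid; 5 3,5-bis(benzyloxy)phenol
Product: 6 3,5-bis(benzyloxy)phenyl (S)-2-azido-3-[4-(tert-butyldimethylsilyloxy)phenyl]propanoate
Conditions: DIC, DMAP (5 mol%), CH2Cl2, 0 °C
Reagents that add atoms: none
Why: Steglich esterification; an alpha-azido acid cannot form an oxazolone and only catalytic DMAP is present in the cold, so the aryl ester should form with retention at the alpha-carbon.

Step 4
Reactants: 6 3,5-bis(benzyloxy)phenyl (S)-2-azido-3-[4-(tert-butyldimethylsilyloxy)phenyl]propanoate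
Product: 7 3,5-bis(benzyloxy)phenyl (S)-2-azido-3-(4-hydroxyphenyl)propanoate
Conditions: HF·pyridine, THF, 0 °C → rt
Reagents that add atoms: none
Why: Fluoride cleavage of an aryl silyl ether under acidic rather than basic conditions frees the phenol without forming a phenoxide that could transacylate the activated aryl ester or enolise the alpha-azido ester.

Step 5
Reactants: 7 3,5-bis(benzyloxy)phenyl (S)-2-azido-3-(4-hydroxyphenyl)propanoate
Product: 9 (3S,4R)-3-azido-5,7-bis(benzyloxy)-4-(4-hydroxyphenyl)chroman-2-one, via para-quinone methide 8 (not isolated)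
Conditions: DDQ (1.0 equiv, slow addition), CH2Cl2/1,1,1,3,3,3-hexafluoropropan-2-ol (HFIP) 4:1, 0.005 M, −20 → 0 °C
Reagents that add atoms: none
Why: Proposed new method: DDQ takes the phenolic hydrogen and a hydride from benzylic C4 of 7 to give para-quinone methide 8, and C4a of the ester arene then adds to the exocyclic carbon C4, which is activated by hydrogen bonding to HFIP and to the acidic hydroquinone formed, in an intramolecular Friedel–Crafts 1,6-addition that rearomatises both rings. The closest known reaction types are the DDQ oxidation of 4-alkylphenols and tyrosine derivatives through para-quinone methides, the acid-catalysed 1,6-addition of electron-rich arenes to para-quinone methides, and the acid-mediated cyclisation of aryl cinnamates to 4-arylchroman-2-ones; their combination on an amino-acid aryl ester is untested. The lactone ring closes 6-exo-trig with respect to the C4=C1'' bond and has to pass through the less populated s-cis rotamer of the ester. C4 is controlled by the C3 centre inherited from L-tyrosine: 1,3-allylic strain turns C3–H into the plane of the quinone methide towards its ortho C–H, azide and ester carbonyl then occupy opposite faces, and the tethered arene can reach only the face anti to the azide, which gives the 3,4-trans lactone, (4R) from the (S)-azide. The step needs ring closure to outrun loss of the C3 proton from 8 (tautomerisation to the achiral alpha-azidocinnamate) and needs 9 to escape a second dehydrogenation at its doubly benzylic C4–H; a doubly activated C4a (one ortho and one para benzyloxy group) held in a six-membered transition state, a base-free ionising medium, high dilution and slow addition of one equivalent of DDQ in the cold are meant to secure both. Site selectivity is built in, because the two carbons ortho to the ester oxygen are equivalent and the para carbon cannot reach C4, and neither the azide nor unsubstituted benzyl aryl ethers are attacked by DDQ under these conditions.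

Step 6
Reactants: 9 (3S,4R)-3-azido-5,7-bis(benzyloxy)-4-(4-hydroxyphenyl)chroman-2-one
Product: 11 (3S,4R)-3-amino-5,7-bis(benzyloxy)-4-(4-hydroxyphenyl)chroman-2-one hydrochloride, via iminophosphorane 10 (not isolated)
Conditions: PMe3 (1.1 equiv), THF, 0 °C; then 1 M aq HCl, 0 °C → rt
Reagents that add atoms: hydrogen chloride, Cl
Why: Staudinger reduction; the electron-poor azide reacts quickly with PMe3, and acidic hydrolysis of the iminophosphorane gives the amine directly as its salt, so it cannot open the aryl lactone of a second molecule and the benzyl ethers are untouched.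

Step 7
Reactants: 11 (3S,4R)-3-amino-5,7-bis(benzyloxy)-4-(4-hydroxyphenyl)chroman-2-one hydrochloride
Product: 14 (4R)-5,7-bis(benzyloxy)-4-(4-hydroxyphenyl)chroman-2-one, via free amine 12 (not isolated), via diazene 13 (not isolated)
Conditions: iPr2NEt (1.0 equiv), N-(benzyloxy)-N-(pivaloyloxy)-4-(trifluoromethyl)benzamide (1.3 equiv), MeCN, rt → 45 °C
Reagents that add atoms: none
Why: Anomeric-amide hydrodeamination of a primary amine, a reaction type established for alpha-amino acid derivatives: N-amination and loss of the ester fragment give a monosubstituted diazene that expels N2 in a radical chain and leaves C3 as CH2, while C4 is not involved and stays (R).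

Step 8
Reactants: 14 (4R)-5,7-bis(benzyloxy)-4-(4-hydroxyphenyl)chroman-2-one
Product: 15 (4R)-5,7-bis(benzyloxy)-4-[4-(benzyloxy)phenyl]chroman-2-one
Conditions: BnOH, PPh3, DIAD, THF, 0 °C → rt
Reagents that add atoms: benzyl alcohol, OCc1ccccc1
Why: Mitsunobu etherification alkylates the phenol under neutral conditions, avoids the carbonate/phenoxide medium that could open the aryl lactone, and installs the same hydrogenolysable group used elsewhere before any enolate chemistry.

Step 9
Reactants: 16 2,3,4-trihydroxybenzaldehyde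
Product: 17 2,3,4-tris(benzyloxy)benzaldehyde
Conditions: BnBr (3.5 equiv), K2CO3, DMF, 60 °C
Reagents that add atoms: benzyl bromide, BrCc1ccccc1
Why: Williamson etherification of all three phenols; benzyl is chosen so that one neutral hydrogenolysis can end the synthesis.

Step 10
Reactants: 17 2,3,4-tris(benzyloxy)benzaldehyde
Product: 19 2,3,4-tris(benzyloxy)phenol, via aryl formate 18 (not isolated)
Conditions: mCPBA, CH2Cl2, rt; aq NaHCO3 wash; then K2CO3 (cat.), MeOH, rt
Reagents that add atoms: 3-chloroperoxybenzoic acid, OOC(=O)c1cccc(Cl)c1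
Why: Baeyer–Villiger oxidation of an electron-rich benzaldehyde proceeds with aryl migration to the aryl formate, whose methanolysis frees the fourth ring oxygen as a phenol.

Step 11
Reactants: 19 2,3,4-tris(benzyloxy)phenol
Product: 20 3,4,5-tris(benzyloxy)-2-hydroxybenzaldehyde
Conditions: MgCl2, Et3N, paraformaldehyde, MeCN, reflux; then 1 M HCl
Reagents that add atoms: paraformaldehyde (as formaldehyde), C=O
Why: Magnesium-mediated ortho-formylation (Casnati–Skattebøl reaction) delivers formaldehyde within the magnesium phenoxide chelate to the only free ortho carbon.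

Step 12
Reactants: 20 3,4,5-tris(benzyloxy)-2-hydroxybenzaldehyde
Product: 21 2,3,4,5-tetrakis(benzyloxy)benzaldehyde
Conditions: BnBr, K2CO3, DMF, 50 °C
Reagents that add atoms: benzyl bromide, BrCc1ccccc1
Why: Williamson etherification caps the oxygen that becomes O8', so that the next oxygen introduced is the only free one.

Step 13
Reactants: 21 2,3,4,5-tetrakis(benzyloxy)benzaldehyde
Product: 23 2,3,4,5-tetrakis(benzyloxy)phenol, via aryl formate 22 (not isolated)
Conditions: mCPBA, CH2Cl2, rt; aq NaHCO3 wash; then K2CO3 (cat.), MeOH, rt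
Reagents that add atoms: 3-chloroperoxybenzoic acid, OOC(=O)c1cccc(Cl)c1
Why: A second Baeyer–Villiger oxidation and methanolysis supply the fifth ring oxygen (future O1') as the only free OH, next to the single remaining aromatic C–H.

Step 14
Reactants: 23 2,3,4,5-tetrakis(benzyloxy)phenol
Product: 24 2,3,4,5-tetrakis(benzyloxy)-6-hydroxybenzaldehyde
Conditions: MgCl2, Et3N, paraformaldehyde, MeCN, reflux; then 1 M HCl
Reagents that add atoms: paraformaldehyde (as formaldehyde), C=O
Why: The same Casnati–Skattebøl ortho-formylation can react only at the last aromatic C–H (future C4a') and installs C4'.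

Step 15
Reactants: 24 2,3,4,5-tetrakis(benzyloxy)-6-hydroxybenzaldehyde; 25 ethyl (triphenylphosphoranylidene)acetate
Product: 27 5,6,7,8-tetrakis(benzyloxy)-2H-chromen-2-one, via hydroxycinnamate 26 (not isolated)
Conditions: N,N-diethylaniline, reflux
Reagents that add atoms: none
Why: Wittig olefination with a stabilised ylide followed by thermal E/Z isomerisation and lactonisation is the classical salicylaldehyde-to-coumarin sequence and also works for 6-alkoxysalicylaldehydes.

Step 16
Reactants: 27 5,6,7,8-tetrakis(benzyloxy)-2H-chromen-2-one; 28 4-(benzyloxy)phenylboronic acid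
Product: 29 (4R)-5,6,7,8-tetrakis(benzyloxy)-4-[4-(benzyloxy)phenyl]chroman-2-one
Conditions: Rh(acac)(C2H4)2 (3 mol%), (R)-SEGPHOS (3.3 mol%), 28 (excess), dioxane/H2O 10:1, 60 °C; mildly acidic work-up
Reagents that add atoms: none
Why: Hayashi–Miyaura asymmetric conjugate addition, established for coumarins, sets C4' by catalyst control, the (R)-ligand being the enantiomer that gives (R)-4-arylchroman-2-ones.

Step 17
Reactants: 15 (4R)-5,7-bis(benzyloxy)-4-[4-(benzyloxy)phenyl]chroman-2-one; 29 (4R)-5,6,7,8-tetrakis(benzyloxy)-4-[4-(benzyloxy)phenyl]chroman-2-one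
Product: 32 (3R,4R,3'R,4'R)-5,7,5',6',7',8'-hexakis(benzyloxy)-4,4'-bis[4-(benzyloxy)phenyl]-3,3'-bichroman-2,2'-dione (trans/trans isomer), via lithium enolate 30 (not isolated), via lithium enolate 31 (not isolated)
Conditions: 15 (2 equiv) and 29 (1 equiv) added to LDA (3.1 equiv), THF, −78 °C; Cu(2-ethylhexanoate)2 (3.3 equiv), −78 → −20 °C
Reagents that add atoms: none
Why: Oxidative enolate heterocoupling by single-electron oxidation with divalent copper, in which each enolate carbon should bond anti to its pseudoaxial C4 aryl group (3,4-trans and 3',4'-trans); the excess of 15 biases a near-statistical mixture towards the cross product, the three dimers differ by two benzyloxy groups each and should separate on silica, and any C3/C3' isomers converge in step 18.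

Step 18
Reactants: 32 trans/trans dimer
Product: 34 (3S,4R,3'S,4'R)-5,7,5',6',7',8'-hexakis(benzyloxy)-4,4'-bis[4-(benzyloxy)phenyl]-3,3'-bichroman-2,2'-dione (cis/cis isomer), via dilithium bis-enolate 33 (not isolated)
Conditions: LDA (4 equiv), THF, −78 → −45 °C, argon; then AcOH (excess) in THF, −78 °C
Reagents that add atoms: none
Why: Kinetic protonation of lactone enolates, the reaction type used to reach contra-thermodynamic aryl-substituted lactones: in the succinate-type bis-enolate each planar C3 is shielded on one face by the pseudoaxial C4 aryl group, so the proton enters anti to it, pushes the C3–C3' bond cis to the aryl group, and the irreversible acidic quench prevents re-equilibration.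

Step 19
Reactants: 34 cis/cis octabenzyl ether
Product: 35 (3S,4R,3'S,4'R)-5,7,5',6',7',8'-hexahydroxy-4,4'-bis(4-hydroxyphenyl)-3,3'-bichroman-2,2'-dione (CNP0064734.1)
Conditions: H2 (1 atm), 10% Pd/C, THF/EtOAc, rt; filtration under argon
Reagents that add atoms: none
Why: Catalytic hydrogenolysis removes all eight benzyl ethers under neutral, non-nucleophilic conditions that neither epimerise C3/C3' nor open the aryl lactones, and exclusion of air protects the tetrahydroxyarene.

Compound list
1 | L-tyrosine | N[C@@H](Cc1ccc(O)cc1)C(=O)O | starting material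
2 | (S)-2-azido-3-(4-hydroxyphenyl)propanoic acid | O=C(O)[C@H](Cc1ccc(O)cc1)N=[N+]=[N-] | intermediate
3 | tert-butyldimethylsilyl (S)-2-azido-3-[4-(tert-butyldimethylsilyloxy)phenyl]propanoate | O=C(O[Si](C)(C)C(C)(C)C)[C@H](Cc1ccc(O[Si](C)(C)C(C)(C)C)cc1)N=[N+]=[N-] | intermediate
4 | (S)-2-azido-3-[4-(tert-butyldimethylsilyloxy)phenyl]propanoic acid | O=C(O)[C@H](Cc1ccc(O[Si](C)(C)C(C)(C)C)cc1)N=[N+]=[N-] | intermediate
5 | 3,5-bis(benzyloxy)phenol | Oc1cc(OCc2ccccc2)cc(OCc2ccccc2)c1 | starting material
6 | 3,5-bis(benzyloxy)phenyl (S)-2-azido-3-[4-(tert-butyldimethylsilyloxy)phenyl]propanoate | O=C(Oc1cc(OCc2ccccc2)cc(OCc2ccccc2)c1)[C@H](Cc1ccc(O[Si](C)(C)C(C)(C)C)cc1)N=[N+]=[N-] | intermediate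
7 | 3,5-bis(benzyloxy)phenyl (S)-2-azido-3-(4-hydroxyphenyl)propanoate | O=C(Oc1cc(OCc2ccccc2)cc(OCc2ccccc2)c1)[C@H](Cc1ccc(O)cc1)N=[N+]=[N-] | intermediate
8 | 3,5-bis(benzyloxy)phenyl (S)-2-azido-3-(4-oxocyclohexa-2,5-dien-1-ylidene)propanoate | O=C(Oc1cc(OCc2ccccc2)cc(OCc2ccccc2)c1)[C@H](C=C1C=CC(=O)C=C1)N=[N+]=[N-] | intermediate
9 | (3S,4R)-3-azido-5,7-bis(benzyloxy)-4-(4-hydroxyphenyl)chroman-2-one | O=C1Oc2cc(OCc3ccccc3)cc(OCc3ccccc3)c2[C@@H](c2ccc(O)cc2)[C@@H]1N=[N+]=[N-] | intermediate
10 | (3S,4R)-5,7-bis(benzyloxy)-4-(4-hydroxyphenyl)-3-[(trimethylphosphoranylidene)amino]chroman-2-one | O=C1Oc2cc(OCc3ccccc3)cc(OCc3ccccc3)c2[C@@H](c2ccc(O)cc2)[C@@H]1N=P(C)(C)C | intermediate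
11 | (3S,4R)-3-amino-5,7-bis(benzyloxy)-4-(4-hydroxyphenyl)chroman-2-one hydrochloride | O=C1Oc2cc(OCc3ccccc3)cc(OCc3ccccc3)c2[C@@H](c2ccc(O)cc2)[C@@H]1N.Cl | intermediate
12 | (3S,4R)-3-amino-5,7-bis(benzyloxy)-4-(4-hydroxyphenyl)chroman-2-one | O=C1Oc2cc(OCc3ccccc3)cc(OCc3ccccc3)c2[C@@H](c2ccc(O)cc2)[C@@H]1N | intermediate
13 | (3S,4R)-5,7-bis(benzyloxy)-3-diazenyl-4-(4-hydroxyphenyl)chroman-2-one | O=C1Oc2cc(OCc3ccccc3)cc(OCc3ccccc3)c2[C@@H](c2ccc(O)cc2)[C@@H]1N=N | intermediate
14 | (4R)-5,7-bis(benzyloxy)-4-(4-hydroxyphenyl)chroman-2-one | O=C1Oc2cc(OCc3ccccc3)cc(OCc3ccccc3)c2[C@@H](c2ccc(O)cc2)C1 | intermediate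
15 | (4R)-5,7-bis(benzyloxy)-4-[4-(benzyloxy)phenyl]chroman-2-one | O=C1Oc2cc(OCc3ccccc3)cc(OCc3ccccc3)c2[C@@H](c2ccc(OCc3ccccc3)cc2)C1 | intermediate
16 | 2,3,4-trihydroxybenzaldehyde | O=Cc1ccc(O)c(O)c1O | starting material
17 | 2,3,4-tris(benzyloxy)benzaldehyde | O=Cc1ccc(OCc2ccccc2)c(OCc2ccccc2)c1OCc1ccccc1 | intermediate
18 | 2,3,4-tris(benzyloxy)phenyl formate | O=COc1ccc(OCc2ccccc2)c(OCc2ccccc2)c1OCc1ccccc1 | intermediate
19 | 2,3,4-tris(benzyloxy)phenol | Oc1ccc(OCc2ccccc2)c(OCc2ccccc2)c1OCc1ccccc1 | intermediate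
20 | 3,4,5-tris(benzyloxy)-2-hydroxybenzaldehyde | O=Cc1cc(OCc2ccccc2)c(OCc2ccccc2)c(OCc2ccccc2)c1O | intermediate
21 | 2,3,4,5-tetrakis(benzyloxy)benzaldehyde | O=Cc1cc(OCc2ccccc2)c(OCc2ccccc2)c(OCc2ccccc2)c1OCc1ccccc1 | intermediate
22 | 2,3,4,5-tetrakis(benzyloxy)phenyl formate | O=COc1cc(OCc2ccccc2)c(OCc2ccccc2)c(OCc2ccccc2)c1OCc1ccccc1 | intermediate
23 | 2,3,4,5-tetrakis(benzyloxy)phenol | Oc1cc(OCc2ccccc2)c(OCc2ccccc2)c(OCc2ccccc2)c1OCc1ccccc1 | intermediate
24 | 2,3,4,5-tetrakis(benzyloxy)-6-hydroxybenzaldehyde | O=Cc1c(O)c(OCc2ccccc2)c(OCc2ccccc2)c(OCc2ccccc2)c1OCc1ccccc1 | intermediate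
25 | ethyl (triphenylphosphoranylidene)acetate | CCOC(=O)C=P(c1ccccc1)(c1ccccc1)c1ccccc1 | starting material
26 | ethyl (E)-3-[2,3,4,5-tetrakis(benzyloxy)-6-hydroxyphenyl]prop-2-enoate | CCOC(=O)/C=C/c1c(O)c(OCc2ccccc2)c(OCc2ccccc2)c(OCc2ccccc2)c1OCc1ccccc1 | intermediate
27 | 5,6,7,8-tetrakis(benzyloxy)-2H-chromen-2-one | O=C1Oc2c(OCc3ccccc3)c(OCc3ccccc3)c(OCc3ccccc3)c(OCc3ccccc3)c2C=C1 | intermediate
28 | 4-(benzyloxy)phenylboronic acid | OB(O)c1ccc(OCc2ccccc2)cc1 | starting material
29 | (4R)-5,6,7,8-tetrakis(benzyloxy)-4-[4-(benzyloxy)phenyl]chroman-2-one | O=C1Oc2c(OCc3ccccc3)c(OCc3ccccc3)c(OCc3ccccc3)c(OCc3ccccc3)c2[C@@H](c2ccc(OCc3ccccc3)cc2)C1 | intermediate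
30 | lithium enolate of 15 | [Li]OC=1Oc2cc(OCc3ccccc3)cc(OCc3ccccc3)c2[C@@H](c2ccc(OCc3ccccc3)cc2)C=1 | intermediate
31 | lithium enolate of 29 | [Li]OC=1Oc2c(OCc3ccccc3)c(OCc3ccccc3)c(OCc3ccccc3)c(OCc3ccccc3)c2[C@@H](c2ccc(OCc3ccccc3)cc2)C=1 | intermediate
32 | (3R,4R,3'R,4'R)-octabenzyl ether, 3,4-trans and 3',4'-trans | O=C1Oc2cc(OCc3ccccc3)cc(OCc3ccccc3)c2[C@@H](c2ccc(OCc3ccccc3)cc2)[C@@H]1[C@@H]1C(=O)Oc2c(OCc3ccccc3)c(OCc3ccccc3)c(OCc3ccccc3)c(OCc3ccccc3)c2[C@H]1c1ccc(OCc2ccccc2)cc1 | intermediate
33 | (4R,4'R)-dilithium bis-enolate of 32 | [Li]OC=1Oc2cc(OCc3ccccc3)cc(OCc3ccccc3)c2[C@@H](c2ccc(OCc3ccccc3)cc2)C=1C1=C(O[Li])Oc2c(OCc3ccccc3)c(OCc3ccccc3)c(OCc3ccccc3)c(OCc3ccccc3)c2[C@H]1c1ccc(OCc2ccccc2)cc1 | intermediate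
34 | (3S,4R,3'S,4'R)-octabenzyl ether, 3,4-cis and 3',4'-cis | O=C1Oc2cc(OCc3ccccc3)cc(OCc3ccccc3)c2[C@@H](c2ccc(OCc3ccccc3)cc2)[C@H]1[C@H]1C(=O)Oc2c(OCc3ccccc3)c(OCc3ccccc3)c(OCc3ccccc3)c(OCc3ccccc3)c2[C@H]1c1ccc(OCc2ccccc2)cc1 | intermediate
35 | CNP0064734.1, (3S,4R,3'S,4'R)-5,7,5',6',7',8'-hexahydroxy-4,4'-bis(4-hydroxyphenyl)-3,3'-bichroman-2,2'-dione | O=C1Oc2cc(O)cc(O)c2[C@@H](c2ccc(O)cc2)[C@H]1[C@H]1C(=O)Oc2c(O)c(O)c(O)c(O)c2[C@H]1c1ccc(O)cc1 | target

Total step count: 19. Longest linear sequence: 11 (steps 1–8 or steps 9–16, then steps 17–19).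

Steps most likely to fail

**Step 5.** Three things may go wrong.
- The quinone methide may lose its C3 proton faster than the ring closes, because the ester must first reach its s-cis rotamer.
- The product may be dehydrogenated a second time at C4.
- Facial selectivity may be incomplete, which after step 7 would show up as eroded enantiopurity. Crystallisation of 9 is the place to correct this.

The fallback uses known chemistry only, sets out from 5 and sets C4 by catalyst control instead of chirality relay. Magnesium-mediated ortho-formylation (MgCl2, Et3N, paraformaldehyde) would give 2,4-bis(benzyloxy)-6-hydroxybenzaldehyde F1. Wittig olefination with 25 in refluxing N,N-diethylaniline would pass through ethyl (E)-3-[2,4-bis(benzyloxy)-6-hydroxyphenyl]prop-2-enoate F2 to 5,7-bis(benzyloxy)-2H-chromen-2-one F3. Hayashi–Miyaura addition of 28 with Rh(acac)(C2H4)2/(R)-SEGPHOS would then rejoin the route at 15.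

**Step 17.** The two enolates are electronically alike, so homocoupling competes. Bond formation between two carbons that each carry a diarylmethine neighbour may be slow, and the aryl lactone enolates may decay by ring opening on warming.

The fallback sets out from 15 and 29 and gives the two partners opposite polarity.
- Enolate 30 would be quenched with NBS at −78 °C to give (3S,4R)-5,7-bis(benzyloxy)-4-[4-(benzyloxy)phenyl]-3-bromochroman-2-one F4.
- Enolate 31 would be trapped with TMSCl to give the trimethylsilyl ketene acetal of 29 F5.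
- Visible-light photoredox coupling (Ir(ppy)3, blue LED, MeCN/CH2Cl2) of an alpha-bromo carbonyl compound with a silyl enol ether is a known route to 1,4-dicarbonyl compounds.
- It would generate the electrophilic C3 radical from F4, add it to the electron-rich C3' of F5 anti to the aryl group, and after oxidation and desilylation come back at 32 with no homodimer channel.

**Step 18.** Double deprotonation of the hindered succinate may stay incomplete. Protonation may be only partly face-selective at one of the two centres, and the enolates may be oxidised by traces of air.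

The fallback sets out from 32 and delivers both hydrogens by syn-hydrogenation instead of protonation. Bis-enolate 33 would be oxidised with I2 at −78 °C to (E,4R,4'R)-5,7,5',6',7',8'-hexakis(benzyloxy)-4,4'-bis[4-(benzyloxy)phenyl]-3,3'-bichromanylidene-2,2'-dione F6. The E geometry is expected because the Z form would press C4 against C4'. In the E alkene with like configuration at C4 and C4', both aryl groups stand on the same face. Hydrogenation over Pd/C should therefore add both hydrogens from the open face, giving the cis/cis array, and remove the eight benzyl groups in the same operation. This comes back at 35 and bypasses 34.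

Further compounds
F1 | step 5 | 2,4-bis(benzyloxy)-6-hydroxybenzaldehyde | O=Cc1c(O)cc(OCc2ccccc2)cc1OCc1ccccc1
F2 | step 5 | ethyl (E)-3-[2,4-bis(benzyloxy)-6-hydroxyphenyl]prop-2-enoate | CCOC(=O)/C=C/c1c(O)cc(OCc2ccccc2)cc1OCc1ccccc1
F3 | step 5 | 5,7-bis(benzyloxy)-2H-chromen-2-one | O=C1Oc2cc(OCc3ccccc3)cc(OCc3ccccc3)c2C=C1
F4 | step 17 | (3S,4R)-5,7-bis(benzyloxy)-4-[4-(benzyloxy)phenyl]-3-bromochroman-2-one | O=C1Oc2cc(OCc3ccccc3)cc(OCc3ccccc3)c2[C@@H](c2ccc(OCc3ccccc3)cc2)[C@@H]1Br
F5 | step 17 | trimethylsilyl ketene acetal of 29 | C[Si](C)(C)OC=1Oc2c(OCc3ccccc3)c(OCc3ccccc3)c(OCc3ccccc3)c(OCc3ccccc3)c2[C@@H](c2ccc(OCc3ccccc3)cc2)C=1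
F6 | step 18 | (E,4R,4'R)-5,7,5',6',7',8'-hexakis(benzyloxy)-4,4'-bis[4-(benzyloxy)phenyl]-3,3'-bichromanylidene-2,2'-dione | O=C1Oc2cc(OCc3ccccc3)cc(OCc3ccccc3)c2[C@@H](c2ccc(OCc3ccccc3)cc2)/C1=C1\C(=O)Oc2c(OCc3ccccc3)c(OCc3ccccc3)c(OCc3ccccc3)c(OCc3ccccc3)c2[C@H]1c1ccc(OCc2ccccc2)cc1
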